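The route rests on disconnecting C9–C10, which joins the α-carbons of ketones C7 and C11 inside the cyclohexane-1,4-dione ring C6–C7–C9–C10–C11–C13. Because C6 and C13 are quaternary, each ketone enolises only toward C9 or C10. One oxidation of the bis-enolate therefore forges this bond, closes the bicyclo[3.2.1]octanedione and sets C9. The precursor 23 is a dimethoxybenzo-fused bicyclo[3.2.1]octadiene. Its one-carbon bridge C6 is the spiro centre of a 4-isopropenylcyclopentanone and its bridgehead C13 bears an acetyl group. It is built by a Claisen rearrangement (C6–C13), a chromium-mediated closure (C17–C18) and a Friedel–Crafts closure (C18–C19).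

Key step: step 15

Assumption 1: atom labels C1–C26 are those of the target SMILES with the oxygens counted, and stereodescriptors quoted with these labels are CIP descriptors of the compound in question.
Assumption 2: from 18 onward the C4 substituent lies on the same face of the five-membered ring as C18, where a free isopropenyl group could trap any electrophile. It is therefore carried as its phenyl sulfide from step 2 to step 13, and C2 is then an inconsequential epimer mixture left undefined in the SMILES, as is the carbinol carbon of 19.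

Step 1
Reactants: 1 cyclopent-2-en-1-one; 2 isopropenylboronic acid pinacol ester
Product: 3 (3S)-3-(prop-1-en-2-yl)cyclopentan-1-one
Conditions: Rh(acac)(C2H4)2 (3 mol %), (S)-BINAP, dioxane–H2O 10:1, 100 °C
Reagents that add atoms: none
Why: Hayashi–Miyaura asymmetric conjugate addition, in which the alkenylrhodium species inserts the enone on the face left open by (S)-BINAP (the sense established for aryl and alkenyl boron reagents on cyclopentenone), sets C4 as S.

Step 2
Reactants: 3 (3S)-3-(prop-1-en-2-yl)cyclopentan-1-one
Product: 4 (3S)-3-[1-(phenylsulfanyl)propan-2-yl]cyclopentan-1-one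
Conditions: PhSH, AIBN (5 mol %), PhMe, 80 °C
Reagents that add atoms: thiophenol, Sc1ccccc1
Why: Radical thiol–ene addition puts sulfur on terminal C1 through the tertiary C2 radical and so removes the one π-nucleophile that would later face electrophilic C18; the new centre C2 is uncontrolled and is erased in step 13.

Step 3
Reactants: 4 (3S)-3-[1-(phenylsulfanyl)propan-2-yl]cyclopentan-1-one; 5 ethyl formate
Product: 6 (2Z,4S)-2-(hydroxymethylidene)-4-[1-(phenylsulfanyl)propan-2-yl]cyclopentan-1-one
Conditions: NaH, EtOH (cat.), THF, 0 → 25 °C; then 1 M HCl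
Reagents that add atoms: none
Why: The crossed Claisen condensation is reversible, so it formylates the less hindered α-carbon C6 remote from the C4 substituent and is driven by the stable β-keto aldehyde enolate, which installs C18 without touching C4.

Step 4
Reactants: 7 2-iodo-1,4-dimethoxybenzene; 8 prop-2-yn-1-ol
Product: 9 3-(2,5-dimethoxyphenyl)prop-2-yn-1-ol
Conditions: PdCl2(PPh3)2 (2 mol %), CuI (4 mol %), Et3N, THF, 25 °C
Reagents that add atoms: none
Why: Sonogashira coupling of an aryl iodide with a terminal alkyne tolerates the free alcohol and joins C13 to C26.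

Step 5
Reactants: 9 3-(2,5-dimethoxyphenyl)prop-2-yn-1-ol
Product: 11 (Z)-3-(2,5-dimethoxyphenyl)-3-iodoprop-2-en-1-ol, via cyclic sodium alkenylalanate 10 (not isolated)
Conditions: NaAlH2(OCH2CH2OMe)2, THF, 0 → 25 °C; then I2, −78 °C
Reagents that add atoms: iodine, II
Why: Hydroxyl-directed trans-hydroalumination of the propargylic alcohol gives the five-membered alanate with aluminium on C13, and iodinolysis with retention fixes iodine cis to the CH2OH group.

Step 6
Reactants: 8 prop-2-yn-1-ol
Product: 13 (Z)-3-iodo-2-methylprop-2-en-1-ol, via cyclic alkenylmagnesium alkoxide 12 (not isolated)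
Conditions: MeMgBr (2.5 equiv), CuI (10 mol %), THF, −10 → 25 °C; then I2, −10 °C
Reagents that add atoms: methylmagnesium bromide, C[Mg]Br; iodine, II
Why: Copper-catalysed anti-carbomagnesiation delivers methyl to the internal carbon (C15) and magnesium to the terminus (C17) inside an alkoxide chelate, so iodinolysis gives the vinyl iodide with C14 and iodine cis, as the later six-membered ring requires.

Step 7
Reactants: 13 (Z)-3-iodo-2-methylprop-2-en-1-ol
Product: 14 (Z)-3-bromo-1-iodo-2-methylprop-1-ene
Conditions: CBr4, PPh3, CH2Cl2, 0 °C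
Reagents that add atoms: tetrabromomethane, BrC(Br)(Br)Br
Why: Appel bromination of a primary allylic alcohol runs under neutral conditions and keeps both the alkene geometry and the vinyl iodide.

Step 8
Reactants: 11 (Z)-3-(2,5-dimethoxyphenyl)-3-iodoprop-2-en-1-ol; 14 (Z)-3-bromo-1-iodo-2-methylprop-1-ene
Product: 16 (2E,5Z)-3-(2,5-dimethoxyphenyl)-6-iodo-5-methylhexa-2,5-dien-1-ol, via chelated alkenylmagnesium alkoxide 15 (not isolated)
Conditions: iPrMgCl·LiCl (2.1 equiv), THF, −40 °C; Li2CuCl4 (5 mol %), then 14, −40 → 0 °C
Reagents that add atoms: none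
Why: Iodine–magnesium exchange proceeds with retention at the alkoxide-chelated alkenyl iodide, and copper-catalysed allylic substitution at the CH2Br carbon of 14 (the other allyl terminus is blocked by iodine) forms C13–C14 with the aryl group trans to C10.

Step 9
Reactants: 6 (2Z,4S)-2-(hydroxymethylidene)-4-[1-(phenylsulfanyl)propan-2-yl]cyclopentan-1-one; 16 (2E,5Z)-3-(2,5-dimethoxyphenyl)-6-iodo-5-methylhexa-2,5-dien-1-ol
Product: 17 E-configured allyl vinyl ether (O-allylated 6)
Conditions: PPh3, DIAD, THF, 0 → 25 °C
Reagents that add atoms: none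
Why: Mitsunobu O-alkylation of the acidic enol by the primary allylic alcohol (SN2 at C10) avoids an ionisable allylic halide and gives the more stable E enol ether, while any alkylation on the ketone oxygen would converge on the same product in step 10.

Step 10
Reactants: 17 E-configured allyl vinyl ether
Product: 18 quaternary keto aldehyde (C4 S; C6 R; C13 R)
Conditions: PhMe (0.05 M), BHT (cat.), 110 °C, sealed tube, dark
Reagents that add atoms: none
Why: The thermal Claisen rearrangement passes through a chair transition state on the ring face anti to the C4 substituent and forms C6–C13, so the E enol ether and the E allyl alkene translate into the adjacent quaternary centres with aryl and C7 on the same side, and the C=O bond gained makes the step irreversible.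

Step 11
Reactants: 18 quaternary keto aldehyde
Product: 19 spiro[4.5]decenol (C18 carbinol epimers)
Conditions: CrCl2 (6 equiv), NiCl2 (2 mol %), DMF, 25 °C, 5 mM
Reagents that add atoms: none
Why: In the intramolecular Nozaki–Hiyama–Kishi reaction the alkenylchromium reagent forms from the Z vinyl iodide with retention and adds only to the aldehyde, which closes the cyclohexene through C17–C18 and leaves the ketone, vinyl group and sulfide untouched; the carbinol configuration is irrelevant because C18 is ionised next.

Step 12
Reactants: 19 spiro[4.5]decenol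
Product: 20 bridged vinyl sulfide (C4 S; C6 S; C13 R; C18 R)
Conditions: BF3·OEt2 (30 mol %), CH2Cl2, −40 → 0 °C
Reagents that add atoms: none
Why: In this intramolecular Friedel–Crafts allylation, ionisation gives the C18–C17–C15 allyl cation and the aryl group on C13 attacks through C19 (ortho to methoxy) at the secondary terminus C18, the usual regiochemistry of arene terpenylation since it avoids a quaternary centre and keeps the trisubstituted alkene; C18 can only become R because the arene is tied to C13.

Step 13
Reactants: 20 bridged vinyl sulfide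
Product: 22 bridged vinyl ketone bearing the restored isopropenyl group, via phenyl sulfoxide 21 (not isolated)
Conditions: mCPBA (1.0 equiv), CH2Cl2, −78 °C; NaHCO3 wash; then PhMe, CaCO3, 110 °C
Reagents that add atoms: none
Why: Sulfide oxidation at low temperature is far faster than epoxidation, and the thermal syn-elimination of the sulfoxide, whose only β-hydrogen sits on C2, regenerates the isopropenyl group as a single regioisomer.

Step 14
Reactants: 22 bridged vinyl ketone
Product: 23 9′-acetyl-1′,4′-dimethoxy-7′-methyl-4-(prop-1-en-2-yl)-5′,8′-dihydrospiro[cyclopentane-1,10′-[5,9]methanobenzo[7]annulen]-2-one (C4 S; C6 S; C13 R; C18 R)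
Conditions: PdCl2 (10 mol %), CuCl (1 equiv), O2 (1 atm), DMF–H2O 7:1, 25 °C
Reagents that add atoms: water, O
Why: In the Tsuji–Wacker oxidation, divalent palladium binds the monosubstituted vinyl group much faster than the 1,1-disubstituted and trisubstituted alkenes, and Markovnikov hydroxypalladation gives the methyl ketone C11(=O)–C10H3.

Step 15
Reactants: 23 spiro diketone
Product: 25 pentacyclic 7,11-dione dimethyl ether (C4 S; C6 S; C9 R; C13 R; C18 R), via dilithium bis-enolate 24 (not isolated)
Conditions: slow inverse addition of 23 to LiN(iPr)2 (2.5 equiv), THF, −78 °C (final 5 mM); then Cu[O2CCH(Et)Bu]2 (2.2 equiv) in THF, −78 → 0 °C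
Reagents that add atoms: none
Why: Adding 23 slowly to excess amide converts both ketones at once into bis-enolate 24, so no enolate meets a free carbonyl group; this matters because C7 and C11 are also 1,4-related through C6–C13 and a mono-enolate would close a five-membered aldol ring. Divalent copper removes one electron from an enolate to give an α-keto radical (or its copper-bound equivalent) that bonds to the α-carbon of the second enolate, and a second equivalent of oxidant takes the electron of the resulting ketyl; the closest known reaction type is the intramolecular oxidative coupling of ketone bis-enolates by copper or iron salts to cyclic 1,4-diketones. The ring closed is the six-membered dione C6–C7–C9–C10–C11–C13, formally a 6-endo-trig closure because both carbons of the accepting enolate end up in the ring, and it turns the cyclopentanone into a bicyclo[3.2.1]octane. The only new stereocentre, C9, is fixed as R by the tether, since C10 hangs from C13 on one face of the cyclopentanone enolate while the C4 isopropenyl group lies on the other face and ends up exo. Regioselectivity is built in because quaternary C6 and C13 leave C9 and C10 as the only enolisable carbons, dilution suppresses dimerisation, and the enolates are oxidised at potentials far below that of the dimethoxyarene, so the mild carboxylate oxidant leaves arene and alkenes alone.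

Step 16
Reactants: 25 pentacyclic dione dimethyl ether
Product: 26 pentacyclic quinone
Conditions: (NH4)2Ce(NO3)6 (2.5 equiv), MeCN–H2O 2:1, 0 °C
Reagents that add atoms: water, O
Why: Oxidative demethylation of a 1,4-dimethoxyarene by tetravalent cerium goes through the arene radical cation and water attack, spares isolated alkenes and ketones, and gives a quinone that cannot tautomerise because both flanking carbons are bridgeheads.

Step 17
Reactants: 26 pentacyclic quinone
Product: 27 target hydroquinone CNP0287617.1
Conditions: Na2S2O4, H2O–EtOAc, 25 °C, argon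
Reagents that add atoms: none
Why: Dithionite reduces the quinone by two electrons to the hydroquinone under neutral two-phase conditions that leave ketones, alkenes and all five stereocentres unchanged.

Compound list
1 | cyclopent-2-en-1-one | O=C1C=CCC1 | starting material
2 | isopropenylboronic acid pinacol ester | C=C(C)B1OC(C)(C)C(C)(C)O1 | starting material
3 | (3S)-3-(prop-1-en-2-yl)cyclopentan-1-one | C=C(C)[C@H]1CCC(=O)C1 | intermediate
4 | (3S)-3-[1-(phenylsulfanyl)propan-2-yl]cyclopentan-1-one (C2 epimers) | CC(CSc1ccccc1)[C@H]1CCC(=O)C1 | intermediate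
5 | ethyl formate | CCOC=O | starting material
6 | (2Z,4S)-2-(hydroxymethylidene)-4-[1-(phenylsulfanyl)propan-2-yl]cyclopentan-1-one | CC(CSc1ccccc1)[C@H]1C/C(=C/O)C(=O)C1 | intermediate
7 | 2-iodo-1,4-dimethoxybenzene | COc1ccc(OC)c(I)c1 | starting material
8 | prop-2-yn-1-ol | C#CCO | starting material
9 | 3-(2,5-dimethoxyphenyl)prop-2-yn-1-ol | OCC#Cc1cc(OC)ccc1OC | intermediate
10 | sodium 3-(2,5-dimethoxyphenyl)-2,2-bis(2-methoxyethoxy)-1-oxa-2-aluminatacyclopent-3-ene | [Na+].COCCO[Al-]1(OCCOC)OCC=C1c1cc(OC)ccc1OC | intermediate
11 | (Z)-3-(2,5-dimethoxyphenyl)-3-iodoprop-2-en-1-ol | OC/C=C(\I)c1cc(OC)ccc1OC | intermediate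
12 | 4-methyl-1-oxa-2-magnesacyclopent-3-ene | CC1=C[Mg]OC1 | intermediate
13 | (Z)-3-iodo-2-methylprop-2-en-1-ol | OC/C(C)=C\I | intermediate
14 | (Z)-3-bromo-1-iodo-2-methylprop-1-ene | BrC/C(C)=C\I | intermediate
15 | 3-(2,5-dimethoxyphenyl)-1-oxa-2-magnesacyclopent-3-ene | COc1ccc(OC)c(c1)C1=CCO[Mg]1 | intermediate
16 | (2E,5Z)-3-(2,5-dimethoxyphenyl)-6-iodo-5-methylhexa-2,5-dien-1-ol | OC/C=C(\C/C(C)=C\I)c1cc(OC)ccc1OC | intermediate
17 | (2E,4S)-2-({[(2E,5Z)-3-(2,5-dimethoxyphenyl)-6-iodo-5-methylhexa-2,5-dien-1-yl]oxy}methylidene)-4-[1-(phenylsulfanyl)propan-2-yl]cyclopentan-1-one | CC(CSc1ccccc1)[C@H]1C/C(=C\OC/C=C(\C/C(C)=C\I)c2cc(OC)ccc2OC)C(=O)C1 | intermediate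
18 | (1R,4S)-1-[(3R,5Z)-3-(2,5-dimethoxyphenyl)-6-iodo-5-methylhexa-1,5-dien-3-yl]-2-oxo-4-[1-(phenylsulfanyl)propan-2-yl]cyclopentane-1-carbaldehyde | CC(CSc1ccccc1)[C@H]1C[C@@](C=O)(C(=O)C1)[C@@](C=C)(C/C(C)=C\I)c1cc(OC)ccc1OC | intermediate
19 | (3S,5R,10R)-10-(2,5-dimethoxyphenyl)-10-ethenyl-6-hydroxy-8-methyl-3-[1-(phenylsulfanyl)propan-2-yl]spiro[4.5]dec-7-en-1-one (carbinol epimers) | CC(CSc1ccccc1)[C@H]1C[C@@]2(C(=O)C1)[C@@](C=C)(CC(C)=CC2O)c1cc(OC)ccc1OC | intermediate
20 | 9′-ethenyl-1′,4′-dimethoxy-7′-methyl-4-[1-(phenylsulfanyl)propan-2-yl]-5′,8′-dihydrospiro[cyclopentane-1,10′-[5,9]methanobenzo[7]annulen]-2-one (C4 S, C6 S, C13 R, C18 R) | CC(CSc1ccccc1)[C@H]1C[C@@]2(C(=O)C1)[C@@]1(C=C)CC(C)=C[C@@H]2c2c(OC)ccc(OC)c21 | intermediate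
21 | phenyl sulfoxide of 20 (sulfur and C2 epimers) | CC(CS(=O)c1ccccc1)[C@H]1C[C@@]2(C(=O)C1)[C@@]1(C=C)CC(C)=C[C@@H]2c2c(OC)ccc(OC)c21 | intermediate
22 | 9′-ethenyl-1′,4′-dimethoxy-7′-methyl-4-(prop-1-en-2-yl)-5′,8′-dihydrospiro[cyclopentane-1,10′-[5,9]methanobenzo[7]annulen]-2-one (C4 S, C6 S, C13 R, C18 R) | C=C(C)[C@H]1C[C@@]2(C(=O)C1)[C@@]1(C=C)CC(C)=C[C@@H]2c2c(OC)ccc(OC)c21 | intermediate
23 | 9′-acetyl-1′,4′-dimethoxy-7′-methyl-4-(prop-1-en-2-yl)-5′,8′-dihydrospiro[cyclopentane-1,10′-[5,9]methanobenzo[7]annulen]-2-one (C4 S, C6 S, C13 R, C18 R) | C=C(C)[C@H]1C[C@@]2(C(=O)C1)[C@@]1(C(C)=O)CC(C)=C[C@@H]2c2c(OC)ccc(OC)c21 | intermediate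
24 | dilithium bis-enolate of 23 (C7=C9 and C11=C10 enolates) | [Li+].[Li+].C=C(C)[C@H]1C[C@@]2(C([O-])=C1)[C@@]1(C(=C)[O-])CC(C)=C[C@@H]2c2c(OC)ccc(OC)c21 | intermediate
25 | hydroquinone dimethyl ether of the target, C9–C10 closed (C4 S, C6 S, C9 R, C13 R, C18 R) | C=C(C)[C@H]1C[C@@]23C(=O)[C@@H]1CC(=O)[C@@]21CC(C)=C[C@@H]3c2c(OC)ccc(OC)c21 | intermediate
26 | 1,4-benzoquinone corresponding to the target | C=C(C)[C@H]1C[C@@]23C(=O)[C@@H]1CC(=O)[C@@]21CC(C)=C[C@@H]3C2=C1C(=O)C=CC2=O | intermediate
27 | CNP0287617.1 (C4 S, C6 S, C9 R, C13 R, C18 R) | C=C(C)[C@H]1C[C@@]23C(=O)[C@@H]1CC(=O)[C@@]21CC(C)=C[C@@H]3c2c(O)ccc(O)c21 | target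

Total step count: 17. Longest linear sequence: 12 steps (for example 4, 5, 8, then 9–17).

Steps most likely to fail:

Step 15. A mono-enolate may undergo aldol closure onto the second ketone before deprotonation is complete, the enolates may couple between molecules, or the α-keto radical may add to the C15=C17 alkene. The fallback makes the same bond by two-electron chemistry. It sets out from 23, which is silylated with TMSOTf and Et3N in CH2Cl2 to the bis(trimethylsilyl) enol ether F1. One equivalent of NBS at −78 °C brominates the unhindered terminal enol ether to give the bromomethyl ketone silyl enol ether F2. Anhydrous Bu4NF at high dilution then releases the C9 enolate, which displaces bromide in a six-membered intramolecular alkylation from the C13 face, and the route is rejoined at 25.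

Step 10. The ether may ionise into a stabilised enolate and allyl cation that recombine at the primary terminus C10. The push–pull enol ether may lose its geometry and erode the C6/C13 relationship, or the product may undergo a subsequent Cope rearrangement. The fallback moves the rearrangement to a ring-locked enol ether with a poorer leaving enolate, a system known to build adjacent quaternary carbons on 2-oxocyclopentanecarboxylates.
- It sets out from 4, which is carboxylated with NaH and dimethyl carbonate to the β-keto ester F3.
- F3 is O-allylated with 16 under Mitsunobu conditions to the cyclic allyl enol ether F4.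
- Warming F4 to about 80 °C should give, through the same chair and the same ring face, the quaternary β-keto ester F5.
- Excess iBu2AlH reduces ester and ketone to the diol F6.
- Dess–Martin periodinane oxidises both alcohols, and the route is rejoined at 18.

Step 12. The allyl cation may lose a proton to give cyclohexadienes, or the arene may attack the tertiary terminus C15. The fallback reverses the order of the two closures and makes C17–C18 by cross-electrophile coupling.
- It sets out from 18, whose aldehyde is attacked by the arene under SnCl4 in CH2Cl2 at −78 °C (the vinyl iodide is too poor a nucleophile to interfere) to give the indanol F7.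
- SOCl2 and 2,6-lutidine convert F7 into the indanyl chloride F8.
- Nickel-catalysed reductive coupling of the benzylic chloride with the vinyl iodide (NiCl2(dme), 4,4′-di-tert-butyl-2,2′-bipyridine, Mn, DMA) closes the three-carbon bridge with the alkene position fixed, and the route is rejoined at 20.

Further compounds
F1 | step 15 | bis(trimethylsilyl) enol ether of 23 | C=C(C)[C@H]1C[C@@]2(C(O[Si](C)(C)C)=C1)[C@@]1(C(=C)O[Si](C)(C)C)CC(C)=C[C@@H]2c2c(OC)ccc(OC)c21
F2 | step 15 | C13 bromoacetyl compound with the C7 trimethylsilyl enol ether retained | C=C(C)[C@H]1C[C@@]2(C(O[Si](C)(C)C)=C1)[C@@]1(C(=O)CBr)CC(C)=C[C@@H]2c2c(OC)ccc(OC)c21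
F3 | step 10 | methyl (4S)-2-oxo-4-[1-(phenylsulfanyl)propan-2-yl]cyclopentane-1-carboxylate | CC(CSc1ccccc1)[C@H]1CC(C(=O)OC)C(=O)C1
F4 | step 10 | methyl (4S)-2-{[(2E,5Z)-3-(2,5-dimethoxyphenyl)-6-iodo-5-methylhexa-2,5-dien-1-yl]oxy}-4-[1-(phenylsulfanyl)propan-2-yl]cyclopent-1-ene-1-carboxylate | CC(CSc1ccccc1)[C@H]1CC(C(=O)OC)=C(OC/C=C(\C/C(C)=C\I)c2cc(OC)ccc2OC)C1
F5 | step 10 | methyl ester analogue of 18 (CO2Me in place of CHO at C6) | CC(CSc1ccccc1)[C@H]1C[C@@](C(=O)OC)(C(=O)C1)[C@@](C=C)(C/C(C)=C\I)c1cc(OC)ccc1OC
F6 | step 10 | diol from F5 (C18 CH2OH, C7 CHOH epimers) | CC(CSc1ccccc1)[C@H]1C[C@@](CO)(C(O)C1)[C@@](C=C)(C/C(C)=C\I)c1cc(OC)ccc1OC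
F7 | step 12 | spiro indanol (C18–C19 closed, C18 carbinol epimers) | CC(CSc1ccccc1)[C@H]1C[C@]2(C(=O)C1)C(O)c1c(OC)ccc(OC)c1[C@]2(C=C)C/C(C)=C\I
F8 | step 12 | spiro indanyl chloride | CC(CSc1ccccc1)[C@H]1C[C@]2(C(=O)C1)C(Cl)c1c(OC)ccc(OC)c1[C@]2(C=C)C/C(C)=C\I
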